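**Retrosynthetic overview**

1. Numbering (briarane): ten-membered ring C1–C10 (C15H3 on C1, C16H3 on C5); cyclohexane C1, C10, C11 (C20H3), C12, C13, C14; lactone C7–O–C19(=O)–C17(C18H3)–C8.
2. Last ring: the cyclohexane, by an intermolecular Diels–Alder reaction (C10–C11 and C1–C14) of the ten-membered E-enone 20 with the 1,3-bis(silyloxy)diene 24. Enabling feature: the fusion bond C1–C10 is shared by the six- and ten-membered rings and adjoins C2, so it can be an E enone double bond (C2=O) inside the macrocycle, while C11–C14 with oxygen on C12 and C14 maps onto a 1,3-dioxygenated butadiene.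
3. Ten-membered ring: Nozaki–Hiyama–Kishi closure of C1–C2 (step 11); before it the lactone, by intramolecular Reformatsky addition to a C8 ketone (step 10).
4. C7–C8–C9 come from the twofold-symmetric bis-propargylic diol 6 (double CBS reduction), desymmetrised by monosilylation; one alkyne becomes the (5Z)-olefin, the other the (E)-C1 iodoalkene.
5. After the key step the C14 oxygen relays to C12 (syn reduction) and C2 (anti reduction), and C11 comes from hydrogenation of a C11=C20 methylene. Ring order: lactone, ten-membered ring, cyclohexane.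

Key step: step 15

Remark: atom numbers in names are the briarane numbers above; configurations are those of the SMILES.
Assumption: 1-propynyllithium and 4-(phenylthio)butan-2-one are taken as commercial.
Assumption: the bromine-bearing carbon of 16 and the carbinol C2 of 19 are epimer mixtures erased in the following step, so their SMILES leave these centres open.

**Route**

Step 1
Reactants: 1 diethyl ketomalonate; 2 propane-1,3-dithiol
Product: 3 diethyl 1,3-dithiane-2,2-dicarboxylate
Conditions: BF3·OEt2 (0.2 equiv), CH2Cl2, 0 °C to rt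
Reagents that add atoms: none
Why: Lewis-acid-catalysed dithioketalisation of the strongly electrophilic central ketone masks the future C8 carbonyl as a base-stable dithiane, with no stereocentre formed.

Step 2
Reactants: 3 diethyl 1,3-dithiane-2,2-dicarboxylate; 4 1-propynyllithium
Product: 5 bis-ynone 1,1'-(1,3-dithiane-2,2-diyl)bis(but-2-yn-1-one)
Conditions: 4 (2.2 equiv), BF3·OEt2 (2.2 equiv), THF, −78 °C
Reagents that add atoms: none
Why: BF3-promoted alkynylation of an ester should stop at the ynone because the boron-bound tetrahedral intermediate survives until work-up, and it installs C5/C6/C16 and C10/C1/C15 at once.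

Step 3
Reactants: 5 bis-ynone
Product: 6 (1R,1'R)-1,1'-(1,3-dithiane-2,2-diyl)bis(but-2-yn-1-ol)
Conditions: (S)-2-methyl-CBS-oxazaborolidine (0.4 equiv), catecholborane (2.5 equiv), CH2Cl2, −78 °C
Reagents that add atoms: none
Why: Double Corey–Bakshi–Shibata reduction in which the alkynyl group is the small and the quaternary dithianyl carbon the large substituent should give R at both carbinols (C7 and C9), the second reduction raising the enantiomeric purity of the twofold-symmetric diol.

Step 4
Reactants: 6 (R,R)-diol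
Product: 7 mono-TBS ether (C9–OTBS and C7–OH)
Conditions: TBSOTf (1.0 equiv), 2,6-lutidine, CH2Cl2, −78 °C
Reagents that add atoms: tert-butyldimethylsilyl triflate CC(C)(C)[Si](C)(C)OS(=O)(=O)C(F)(F)F
Why: The two hydroxyls are homotopic through the twofold axis, so monosilylation gives a single mono-ether and defines which arm becomes C9 (diol and bis-ether are recycled).

Step 5
Reactants: 7 mono-TBS ether
Product: 9 (Z)-iodoalkene (C5–I cis to C7), via cyclic sodium alkenylaluminate 8 (not isolated)
Conditions: NaAlH2(OCH2CH2OMe)2, THF, 0 °C to rt; then I2, −78 °C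
Reagents that add atoms: iodine II
Why: Alkoxide-directed trans-hydroalumination of the free propargylic alcohol puts aluminium on the distal alkyne carbon cis to the carbinol, and iodinolysis with retention gives the (Z)-iodoalkene while the silylated arm, lacking the directing alkoxide, is untouched.

Step 6
Reactants: 9 (Z)-iodoalkene; 10 acrolein diethyl acetal
Product: 12 (5Z)-trisubstituted olefin with C2 diethyl acetal, via alkylborane 11 (not isolated)
Conditions: 10, 9-BBN, THF, rt; then 9, Pd(dppf)Cl2 (5 mol %), AsPh3, Cs2CO3, DMF/H2O, rt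
Reagents that add atoms: none
Why: B-alkyl Suzuki–Miyaura coupling proceeds with retention at the alkenyl iodide, so C4 enters cis to C7 and the (5Z) geometry is fixed.

Step 7
Reactants: 12 (5Z)-olefin alkyne
Product: 14 (E)-C1 iodoalkene, via zirconated alkenylzirconocene 13 (not isolated)
Conditions: Cp2Zr(H)Cl (3 equiv), THF, rt; then I2, 0 °C
Reagents that add atoms: iodine II
Why: Syn hydrozirconation places zirconium on the less hindered methyl-bearing alkyne carbon C1 (excess reagent equilibrates to this isomer) and iodinolysis with retention gives the iodide trans to C9.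

Step 8
Reactants: 14 (E)-C1 iodoalkene
Product: 15 α-hydroxy ketone (C8=O with C7–OH and C9–OTBS)
Conditions: MeI, CaCO3, MeCN/H2O (9:1), 45 °C
Reagents that add atoms: water O
Why: Alkylative dithiane hydrolysis under buffered neutral conditions unmasks the C8 ketone without touching the acetal, the silyl ether, the alkenyl iodide or the two base-labile α-stereocentres.

Step 9
Reactants: 15 α-hydroxy ketone
Product: 16 C7 2-bromopropanoate
Conditions: 2-bromopropanoyl bromide, pyridine, CH2Cl2, −20 °C
Reagents that add atoms: 2-bromopropanoyl bromide CC(Br)C(Br)=O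
Why: Acylation of the only free hydroxyl under weakly basic conditions attaches the Reformatsky donor to O7 without enolising the ketone.

Step 10
Reactants: 16 C7 2-bromopropanoate
Product: 18 aldehyde lactone, via acetal lactone 17 (not isolated)
Conditions: SmI2 (2.2 equiv), THF, −78 °C; then 1 M HCl, THF, rt
Reagents that add atoms: water O
Why: Intramolecular Reformatsky lactonisation, in which SmI2 cleaves the C–Br bond faster than it reduces the ketone and the trivalent samarium enolate adds to C8 through a five-membered transition state that puts the C9 branch trans to the C6 alkenyl group (8R) and the C17 methyl cis to the new hydroxyl (17S, also the stable epimer); dilute acid then frees the C2 aldehyde.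

Step 11
Reactants: 18 aldehyde lactone
Product: 19 ten-membered allylic alcohol (C2 epimers)
Conditions: CrCl2 (8 equiv), NiCl2 (2 mol %), DMSO, rt, slow addition to 0.002 M
Reagents that add atoms: none
Why: Intramolecular Nozaki–Hiyama–Kishi addition of the alkenyl trivalent chromium species to the aldehyde closes the ten-membered ring at C1–C2 with retention of the E geometry, and the C2 configuration does not matter because it is oxidised next.

Step 12
Reactants: 19 ten-membered allylic alcohol
Product: 20 ten-membered (E)-2-methyl enone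
Conditions: Dess–Martin periodinane, CH2Cl2, 0 °C to rt
Reagents that add atoms: none
Why: Dess–Martin oxidation of the only secondary alcohol gives the C2 ketone conjugated to C1=C10, the tertiary C8 hydroxyl being inert.

Step 13
Reactants: 21 4-(phenylthio)butan-2-one
Product: 23 (E)-1-(tert-butyldimethylsilyloxy)-5-(phenylthio)pent-1-en-3-one, via lithium enolate 22 (not isolated)
Conditions: LiN(i-Pr)2, THF, −78 °C; HCO2Et, −78 to 0 °C; then TBSCl, 0 °C
Reagents that add atoms: ethyl formate CCOC=O; tert-butyldimethylsilyl chloride CC(C)(C)[Si](C)(C)Cl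
Why: The kinetic methyl enolate undergoes Claisen formylation and the resulting β-keto aldehyde enolate is O-silylated to the E β-silyloxy enone.

Step 14
Reactants: 23 β-silyloxy enone
Product: 24 (1E,3Z)-1-(tert-butyldimethylsilyloxy)-5-(phenylthio)-3-(trimethylsilyloxy)penta-1,3-diene
Conditions: TMSOTf, Et3N, Et2O, 0 °C
Reagents that add atoms: trimethylsilyl triflate C[Si](C)(C)OS(=O)(=O)C(F)(F)F
Why: Soft enolisation on the only enolisable side gives the Z silyl enol ether, which is the diene with the CH2SPh group (latent C20) in the outside position.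

Step 15
Reactants: 20 ten-membered (E)-enone; 24 bis(silyloxy)diene
Product: 26 tricyclic diketone with C11–CH2SPh and C14–OTBS, via cycloadduct silyl enol ether 25 (not isolated)
Conditions: 24 (3 equiv), toluene, 2,6-di-tert-butyl-4-methylphenol (cat.), 100 °C, sealed tube; then 0.02 M HCl, THF, 0 °C
Reagents that add atoms: none
Why: Thermal normal-electron-demand Diels–Alder reaction, closest to the known cycloadditions of 1-alkoxy-3-silyloxybutadienes with 2-methylcycloalk-2-enones and helped here by the strain of the E double bond in the ten-membered ring. The cyclohexane is closed in one intermolecular [4+2] event, suprafacial on both partners, in which the nucleophilic diene terminus C11 bonds to the enone β-carbon C10 and C14 bonds to C1, the C2 ketone being the only activating group. The E geometry of C1=C10 places the C15 methyl on the new quaternary C1 trans to H10 (trans ring fusion), and the endo position of the C2 carbonyl puts the E silyloxy group of C14 cis to C2, which is 14R. The configuration at C11 (CH2SPh cis to H10) is of no consequence because C11 becomes trigonal in step 16. The step needs facial selectivity relative to C9: the diene should add to the outer face of the macrocycle anti to the fully substituted C8, with the small C9–H turned toward the substituted diene terminus and the C9 silyloxy group near the olefin plane on the C15 side, which gives 10R. The dilute acid cleaves only the trimethylsilyl enol ether and leaves the β-silyloxy ketone intact.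

Step 16
Reactants: 26 tricyclic diketone with C11–CH2SPh
Product: 28 C11=C20 methylene diketone, via sulfoxide 27 (not isolated)
Conditions: mCPBA (1.0 equiv), CH2Cl2, −78 °C; then toluene, 60 °C
Reagents that add atoms: none
Why: Sulfide oxidation is far faster than epoxidation of the trisubstituted C5=C6 olefin, and thermal syn-elimination of the β-keto sulfoxide can only use H11, giving the exocyclic enone.

Step 17
Reactants: 28 C11=C20 methylene diketone
Product: 29 C11-methyl diketone bis-TBS ether
Conditions: H2 (1 atm), RhCl(PPh3)3 (10 mol %), benzene, rt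
Reagents that add atoms: none
Why: RhCl(PPh3)3 hydrogenates the 1,1-disubstituted enone olefin but not the trisubstituted C5=C6, and A(1,3) strain with the methylene turns the C9 branch on C10 axial so that hydrogen adds from the opposite face and the C20 methyl ends cis to C9 (11S).

Step 18
Reactants: 29 C11-methyl diketone bis-TBS ether
Product: 30 triol diketone (C8, C9 and C14 hydroxyls)
Conditions: HF·pyridine, THF/pyridine, 0 °C to rt
Reagents that add atoms: none
Why: Buffered fluoride cleaves both secondary TBS ethers without base, so the β-hydroxy ketone units neither eliminate nor undergo retro-aldol cleavage.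

Step 19
Reactants: 30 triol diketone
Product: 31 C12 alcohol (12,14-cis diol with C2 ketone)
Conditions: Et2BOMe (1.1 equiv), THF/MeOH (4:1), −78 °C; NaBH4 (1.1 equiv), −78 °C; MeOH evaporation
Reagents that add atoms: none
Why: Narasaka–Prasad reduction in which boron chelates O14 and the C12 carbonyl and external hydride attacks anti to the chelate gives the cis-1,3-diol (12S), while the neopentylic C2 ketone in the ten-membered ring should react much more slowly at −78 °C.

Step 20
Reactants: 31 C12 alcohol
Product: 32 pentaol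
Conditions: Me4NBH(OAc)3 (5 equiv), MeCN/AcOH (1:1), −30 °C
Reagents that add atoms: none
Why: Evans–Saksena reduction delivers hydride intramolecularly from the C14 alkoxyborohydride through a chair transition state and gives the 1,3-anti relation of O14 and O2 (2R).

Step 21
Reactants: 32 pentaol
Product: 34 triacetate C12 triethylsilyl ether, via C12 triethylsilyl ether 33 (not isolated)
Conditions: Et3SiCl (1.05 equiv), imidazole, DMF, −30 °C; then Ac2O, DMAP, pyridine, rt to 40 °C
Reagents that add atoms: chlorotriethylsilane CC[Si](Cl)(CC)CC; acetic anhydride CC(=O)OC(C)=O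
Why: The C12 hydroxyl is the only secondary alcohol not flanked by a quaternary carbon and should be silylated first, after which DMAP-catalysed acetylation takes the C2, C9 and C14 hydroxyls and leaves the tertiary C8 hydroxyl free.

Step 22
Reactants: 34 triacetate C12 triethylsilyl ether
Product: 35 CNP0195208.4
Conditions: HF·pyridine, THF, 0 °C
Reagents that add atoms: none
Why: Mild fluoride cleavage of the triethylsilyl ether frees the C12 hydroxyl without touching the acetates or the lactone.

**Compound list**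

1 | diethyl ketomalonate (diethyl 2-oxopropanedioate) | CCOC(=O)C(=O)C(=O)OCC | starting material
2 | propane-1,3-dithiol | SCCCS | starting material
3 | diethyl 1,3-dithiane-2,2-dicarboxylate | CCOC(=O)C1(SCCCS1)C(=O)OCC | intermediate
4 | 1-propynyllithium | [Li]C#CC | starting material
5 | 1,1'-(1,3-dithiane-2,2-diyl)bis(but-2-yn-1-one) | CC#CC(=O)C1(SCCCS1)C(=O)C#CC | intermediate
6 | (1R,1'R)-1,1'-(1,3-dithiane-2,2-diyl)bis(but-2-yn-1-ol) | CC#C[C@@H](O)C1(SCCCS1)[C@H](O)C#CC | intermediate
7 | (1R)-1-{2-[(1R)-1-(tert-butyldimethylsilyloxy)but-2-yn-1-yl]-1,3-dithian-2-yl}but-2-yn-1-ol | CC#C[C@@H](O)C1(SCCCS1)[C@H](O[Si](C)(C)C(C)(C)C)C#CC | intermediate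
8 | cyclic sodium alkenylaluminate (Al on C5 and O7) | CC1=C[C@H](C2(SCCCS2)[C@H](O[Si](C)(C)C(C)(C)C)C#CC)O[Al-]1(OCCOC)OCCOC.[Na+] | intermediate (not isolated)
9 | (1R,2Z)-1-{2-[(1R)-1-(tert-butyldimethylsilyloxy)but-2-yn-1-yl]-1,3-dithian-2-yl}-3-iodobut-2-en-1-ol | C/C(I)=C/[C@@H](O)C1(SCCCS1)[C@H](O[Si](C)(C)C(C)(C)C)C#CC | intermediate
10 | acrolein diethyl acetal (3,3-diethoxyprop-1-ene) | C=CC(OCC)OCC | starting material
11 | 9-(3,3-diethoxypropyl)-9-borabicyclo[3.3.1]nonane | CCOC(OCC)CCB1C2CCCC1CCC2 | intermediate (not isolated)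
12 | (1R,2Z)-1-{2-[(1R)-1-(tert-butyldimethylsilyloxy)but-2-yn-1-yl]-1,3-dithian-2-yl}-6,6-diethoxy-3-methylhex-2-en-1-ol | CCOC(OCC)CC/C(C)=C\[C@@H](O)C1(SCCCS1)[C@H](O[Si](C)(C)C(C)(C)C)C#CC | intermediate
13 | alkenylzirconocene chloride at C1 with zirconium alkoxide at O7 | CCOC(OCC)CC/C(C)=C\[C@@H](O[Zr](Cl)(C1C=CC=C1)C1C=CC=C1)C1(SCCCS1)[C@H](O[Si](C)(C)C(C)(C)C)/C=C(\C)[Zr](Cl)(C1C=CC=C1)C1C=CC=C1 | intermediate (not isolated)
14 | (1R,2Z)-1-{2-[(1R,2E)-1-(tert-butyldimethylsilyloxy)-3-iodobut-2-en-1-yl]-1,3-dithian-2-yl}-6,6-diethoxy-3-methylhex-2-en-1-ol | CCOC(OCC)CC/C(C)=C\[C@@H](O)C1(SCCCS1)[C@H](O[Si](C)(C)C(C)(C)C)/C=C(\C)I | intermediate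
15 | (2E,4R,6R,7Z)-4-(tert-butyldimethylsilyloxy)-11,11-diethoxy-6-hydroxy-2-iodo-8-methylundeca-2,7-dien-5-one | CCOC(OCC)CC/C(C)=C\[C@@H](O)C(=O)[C@H](O[Si](C)(C)C(C)(C)C)/C=C(\C)I | intermediate
16 | 2-bromopropanoate of 15 at O7 (epimers at CHBr) | CCOC(OCC)CC/C(C)=C\[C@@H](OC(=O)C(C)Br)C(=O)[C@H](O[Si](C)(C)C(C)(C)C)/C=C(\C)I | intermediate
17 | (3S,4R,5R)-5-[(1Z)-5,5-diethoxy-2-methylpent-1-en-1-yl]-4-hydroxy-4-[(1R,2E)-1-(tert-butyldimethylsilyloxy)-3-iodobut-2-en-1-yl]-3-methyloxolan-2-one | CCOC(OCC)CC/C(C)=C\[C@H]1OC(=O)[C@@H](C)[C@]1(O)[C@H](O[Si](C)(C)C(C)(C)C)/C=C(\C)I | intermediate (not isolated)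
18 | (4Z)-5-{(2R,3R,4S)-3-hydroxy-3-[(1R,2E)-1-(tert-butyldimethylsilyloxy)-3-iodobut-2-en-1-yl]-4-methyl-5-oxooxolan-2-yl}-4-methylpent-4-enal | O=CCC/C(C)=C\[C@H]1OC(=O)[C@@H](C)[C@]1(O)[C@H](O[Si](C)(C)C(C)(C)C)/C=C(\C)I | intermediate
19 | lactone-fused ten-membered allylic alcohol: C2–OH (epimers), C1(10) E and C5 Z olefins, C8–OH, C9–OTBS | CC(C)(C)[Si](C)(C)O[C@@H]1/C=C(\C)C(O)CC/C(C)=C\[C@H]2OC(=O)[C@@H](C)[C@]12O | intermediate
20 | lactone-fused ten-membered enone: C2 ketone, C1(10) E and C5 Z olefins, C8–OH, C9–OTBS | CC(C)(C)[Si](C)(C)O[C@@H]1/C=C(\C)C(=O)CC/C(C)=C\[C@H]2OC(=O)[C@@H](C)[C@]12O | intermediate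
21 | 4-(phenylthio)butan-2-one | CC(=O)CCSc1ccccc1 | starting material
22 | lithium (Z)-3-oxo-5-(phenylthio)pent-1-en-1-olate | [Li+].[O-]/C=C\C(=O)CCSc1ccccc1 | intermediate (not isolated)
23 | (E)-1-(tert-butyldimethylsilyloxy)-5-(phenylthio)pent-1-en-3-one | CC(C)(C)[Si](C)(C)O/C=C/C(=O)CCSc1ccccc1 | intermediate
24 | (1E,3Z)-1-(tert-butyldimethylsilyloxy)-5-(phenylthio)-3-(trimethylsilyloxy)penta-1,3-diene | CC(C)(C)[Si](C)(C)O/C=C/C(O[Si](C)(C)C)=C/CSc1ccccc1 | intermediate
25 | Diels–Alder adduct: C12 trimethylsilyl enol ether (C12=C13), C11–CH2SPh, C14–OTBS, C9–OTBS, C2 ketone | CC(C)(C)[Si](C)(C)O[C@@H]1[C@@H]2[C@@H](CSc3ccccc3)C(O[Si](C)(C)C)=C[C@@H](O[Si](C)(C)C(C)(C)C)[C@@]2(C)C(=O)CC/C(C)=C\[C@H]2OC(=O)[C@@H](C)[C@]12O | intermediate (not isolated)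
26 | tricyclic 2,12-diketone with C11–CH2SPh, C9–OTBS, C14–OTBS, C8–OH | CC(C)(C)[Si](C)(C)O[C@@H]1[C@@H]2[C@@H](CSc3ccccc3)C(=O)C[C@@H](O[Si](C)(C)C(C)(C)C)[C@@]2(C)C(=O)CC/C(C)=C\[C@H]2OC(=O)[C@@H](C)[C@]12O | intermediate
27 | sulfoxide of 26 (C20–S(O)Ph) | CC(C)(C)[Si](C)(C)O[C@@H]1[C@@H]2[C@@H](CS(=O)c3ccccc3)C(=O)C[C@@H](O[Si](C)(C)C(C)(C)C)[C@@]2(C)C(=O)CC/C(C)=C\[C@H]2OC(=O)[C@@H](C)[C@]12O | intermediate (not isolated)
28 | tricyclic 2,12-diketone with C11=C20 methylene, C9–OTBS, C14–OTBS | CC(C)(C)[Si](C)(C)O[C@@H]1[C@@H]2C(=C)C(=O)C[C@@H](O[Si](C)(C)C(C)(C)C)[C@@]2(C)C(=O)CC/C(C)=C\[C@H]2OC(=O)[C@@H](C)[C@]12O | intermediate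
29 | tricyclic 2,12-diketone with 11S methyl, C9–OTBS, C14–OTBS | CC(C)(C)[Si](C)(C)O[C@@H]1[C@@H]2[C@H](C)C(=O)C[C@@H](O[Si](C)(C)C(C)(C)C)[C@@]2(C)C(=O)CC/C(C)=C\[C@H]2OC(=O)[C@@H](C)[C@]12O | intermediate
30 | 8,9,14-triol 2,12-diketone | O[C@@H]1[C@@H]2[C@H](C)C(=O)C[C@@H](O)[C@@]2(C)C(=O)CC/C(C)=C\[C@H]2OC(=O)[C@@H](C)[C@]12O | intermediate
31 | 8,9,12,14-tetraol 2-ketone (12S) | O[C@@H]1[C@@H]2[C@H](C)[C@@H](O)C[C@@H](O)[C@@]2(C)C(=O)CC/C(C)=C\[C@H]2OC(=O)[C@@H](C)[C@]12O | intermediate
32 | 2,8,9,12,14-pentaol (2R) | O[C@@H]1[C@@H]2[C@H](C)[C@@H](O)C[C@@H](O)[C@@]2(C)[C@H](O)CC/C(C)=C\[C@H]2OC(=O)[C@@H](C)[C@]12O | intermediate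
33 | C12 triethylsilyl ether of 32 | O[C@@H]1[C@@H]2[C@H](C)[C@@H](O[Si](CC)(CC)CC)C[C@@H](O)[C@@]2(C)[C@H](O)CC/C(C)=C\[C@H]2OC(=O)[C@@H](C)[C@]12O | intermediate (not isolated)
34 | 2,9,14-triacetate C12 triethylsilyl ether | CC(=O)O[C@@H]1[C@@H]2[C@H](C)[C@@H](O[Si](CC)(CC)CC)C[C@@H](OC(C)=O)[C@@]2(C)[C@H](OC(C)=O)CC/C(C)=C\[C@H]2OC(=O)[C@@H](C)[C@]12O | intermediate
35 | CNP0195208.4 (2,9,14-triacetoxy-8,12-dihydroxybriar-5Z-en-19,7-olide) | CC(=O)O[C@@H]1[C@@H]2[C@H](C)[C@@H](O)C[C@@H](OC(C)=O)[C@@]2(C)[C@H](OC(C)=O)CC/C(C)=C\[C@H]2OC(=O)[C@@H](C)[C@]12O | target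

**Step count**

Total step count: 22.
Longest linear sequence: 20 steps (steps 1–12 and 15–22); steps 13–14 make the diene from 21.

**Steps most likely to fail**

Step 15 (Diels–Alder). The trisubstituted enone may react too slowly with the 4-substituted diene, or the diene may add to the wrong face of C1=C10 because the C9 stereocentre controls it poorly. Fallback: a stepwise annulation starting from 20 and 24. A TiCl4-promoted Mukaiyama–Michael addition (CH2Cl2, −78 °C) should form only the C10–C11 bond through an open transition state and give the Michael adduct F1, a 1,5-diketone that still carries the β-silyloxy enone. Base-mediated intramolecular Michael addition of the C2 ketone enolate (C1) to C14 (DBU, MeCN, 0 °C) then closes the ring and returns to 26.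

Step 11 (Nozaki–Hiyama–Kishi closure). Medium-ring strain may favour oligomerisation or simple reduction of the alkenyl iodide over ten-membered ring closure. Fallback: a macrocyclic ketone synthesis starting from 18. Pinnick oxidation (NaClO2, NaH2PO4, 2-methylbut-2-ene) should give the carboxylic acid F2, and 2,2'-dipyridyl disulfide with PPh3 the S-(2-pyridyl) thioester F3. Intramolecular nickel/zirconium-mediated coupling of the alkenyl iodide with the thioester (NiBr2(dtbbpy), Cp2ZrCl2, Zn, DMI, high dilution) would then give the enone 20 directly, without passing through 19.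

Step 10 (Reformatsky lactonisation). SmI2 may instead cleave the α-acyloxy group from the ketone, and the configuration at C8 may be poorly controlled in the ring-forming addition. Fallback: an intermolecular, chelation-controlled Reformatsky reaction starting from 15. The zinc enolate of ethyl 2-bromopropanoate (Zn, THF, 0 °C) should add to the C8 ketone held in a five-membered zinc chelate with O7, anti to the C6 alkenyl group, and give the dihydroxy ester F4. The 1 M HCl in THF used in the route then lactonises F4 to 17 and hydrolyses the acetal, returning to 18.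

Further compounds
F1 | step 15 | Michael adduct: ten-membered 2-ketone (C1–H epimers) bearing at C10 the chain CH(CH2SPh)–C(=O)–CH=CH–OTBS | CC(C)(C)[Si](C)(C)O[C@@H]1[C@H](C(CSc3ccccc3)C(=O)/C=C/O[Si](C)(C)C(C)(C)C)C(C)C(=O)CC/C(C)=C\[C@H]2OC(=O)[C@@H](C)[C@]12O
F2 | step 11 | carboxylic acid from 18 (C2 acid) | OC(=O)CC/C(C)=C\[C@H]1OC(=O)[C@@H](C)[C@]1(O)[C@H](O[Si](C)(C)C(C)(C)C)/C=C(\C)I
F3 | step 11 | S-(2-pyridyl) thioester of F2 | O=C(CC/C(C)=C\[C@H]1OC(=O)[C@@H](C)[C@]1(O)[C@H](O[Si](C)(C)C(C)(C)C)/C=C(\C)I)Sc1ccccn1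
F4 | step 10 | ethyl ester of the open-chain 7,8-dihydroxy acid (C17 epimers) | CCOC(OCC)CC/C(C)=C\[C@@H](O)[C@](O)(C(C)C(=O)OCC)[C@H](O[Si](C)(C)C(C)(C)C)/C=C(\C)I
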